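**Retrosynthetic overview**
- The target is a 3-methoxyflavone with oxygen on C5, C7 and C8 of ring A. The O8–acyl bond is cut last, giving a 7-protected 5,8-dihydroxyflavone and (R)-2-methylbutanoic acid.
- Ring C is cut at C4–C4a and O1–C2. This gives 2,5-bis(benzyloxy)benzene-1,3-diol and the benzoyl(methoxy)ketene that methyl 2-methoxybenzoylacetate releases on heating.
- The strategy rests on the oxygen at C8: the phenol that becomes O1 has only one unsubstituted ortho carbon (the future C4a). The blocked resorcinol is mirror-symmetric, so its two phenols and two free carbons are equivalent, and the ether on the future C5 rules out closure to the 5,6,7-isomer.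
- The resorcinol comes from 3,4,5-trihydroxybenzaldehyde by exchanging the formyl carbon for oxygen (Baeyer–Villiger). The ketoester comes from methyl methoxyacetate and benzoyl chloride.
- Rings A and B are bought; ring C is the only ring formed (step 7).

Key step: step 7

Assumption: (R)-2-methylbutanoic acid of high enantiomeric purity is taken as purchasable; ring positions use flavone numbering (O1, C2, C3, C4, C4a, C5–C8, C8a).

**Route**

Step 1
Reactants: 1 3,4,5-trihydroxybenzaldehyde
Product: 2 4-(benzyloxy)-3,5-dihydroxybenzaldehyde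
Conditions: BnBr (1.0 equiv), NaHCO3, NaI (cat.), DMF, 40 °C, N2
Reagents that add atoms: benzyl bromide, BrCc1ccccc1
Why: Williamson etherification under a weak base; the 4-OH, para to the formyl group and flanked by two hydroxyls, is much the most acidic, so one equivalent of electrophile should go to O4.

Step 2
Reactants: 2 4-(benzyloxy)-3,5-dihydroxybenzaldehyde
Product: 3 4-(benzyloxy)-3,5-bis(methoxymethoxy)benzaldehyde
Conditions: MOMCl (2.6 equiv), i-Pr2NEt, CH2Cl2, 0 °C → rt
Reagents that add atoms: chloromethyl methyl ether, COCCl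
Why: O-alkylation with an α-chloro ether (MOM acetal formation) on the two equivalent remaining phenols; aldehyde and benzyl ether are inert.

Step 3
Reactants: 3 4-(benzyloxy)-3,5-bis(methoxymethoxy)benzaldehyde
Product: 5 4-(benzyloxy)-3,5-bis(methoxymethoxy)phenol, via aryl formate 4 (not isolated)
Conditions: mCPBA, CH2Cl2, 0 °C → rt; aq. Na2SO3/NaHCO3 wash; crude 4, K2CO3 (cat.), MeOH, rt
Reagents that add atoms: 3-chloroperoxybenzoic acid, O=C(OO)c1cccc(Cl)c1
Why: Baeyer–Villiger (Dakin-type) oxidation, in which the electron-rich trialkoxyaryl group migrates in preference to hydride to give the aryl formate, which mild methanolysis cleaves to the phenol.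

Step 4
Reactants: 5 4-(benzyloxy)-3,5-bis(methoxymethoxy)phenol
Product: 6 2,5-bis(benzyloxy)-1,3-bis(methoxymethoxy)benzene
Conditions: BnBr, K2CO3, DMF, rt
Reagents that add atoms: benzyl bromide, BrCc1ccccc1
Why: Williamson etherification of the only free phenol.

Step 5
Reactants: 6 2,5-bis(benzyloxy)-1,3-bis(methoxymethoxy)benzene
Product: 7 2,5-bis(benzyloxy)benzene-1,3-diol
Conditions: HCl (conc., cat.), MeOH, 50 °C
Reagents that add atoms: none
Why: Acid-catalysed acetal exchange with methanol removes both MOM groups, while aryl benzyl ethers are stable to dilute methanolic HCl.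

Step 6
Reactants: 8 methyl methoxyacetate; 9 benzoyl chloride
Product: 11 methyl 2-methoxy-3-oxo-3-phenylpropanoate, via lithium ester enolate 10 (not isolated)
Conditions: LiN(SiMe3)2 (2.05 equiv), 8 (2.0 equiv), THF, −78 °C; 9 (1.0 equiv), −78 → −40 °C; aq. NH4Cl
Reagents that add atoms: none
Why: Crossed Claisen-type C-acylation of an ester lithium enolate by an acid chloride; the second equivalent of enolate deprotonates the more acidic β-ketoester as it forms and so prevents a second acylation.

Step 7
Reactants: 7 2,5-bis(benzyloxy)benzene-1,3-diol; 11 methyl 2-methoxy-3-oxo-3-phenylpropanoate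
Product: 15 5,8-bis(benzyloxy)-7-hydroxy-3-methoxyflavone, via benzoyl(methoxy)ketene 12 (not isolated), via aryl ketoester 13 (not isolated), via C-acylated diketone 14 (not isolated)
Conditions: 7 (1.3 equiv), 11 (1.0 equiv), neat, Ar, 240 °C (microwave or metal bath), short reaction time, MeOH and H2O swept out
Reagents that add atoms: none
Why: At this temperature 11 loses methanol to benzoyl(methoxy)ketene 12, which is captured reversibly on a phenol oxygen of 7 as ester 13; the acyl group then passes, in a thermal Fries-type transfer, to the ring carbon ortho to that phenol to give diketone 14, whose neighbouring phenol adds to the benzoyl carbonyl and loses water. The closest known reaction type is the Mentzer pyrone synthesis, the acid-free thermal (also microwave) condensation of phloroglucinol-type phenols with benzoylacetates to flavones. Ring C is closed by 6-exo-trig attack of the future O1 on the ketone carbon followed by dehydration, so that C4–C4a and O1–C2 are the two bonds formed; no stereocentre arises. Chromone and not coumarin is expected because without acid the ring carbon is acylated by the ketene carbon (future C4) and never attacks the ketone, so a Pechmann closure has no entry. The regiochemistry needs no control: C2 of 7 carries an ether, so each phenol has a single free ortho carbon, the two sets are equivalent by the mirror symmetry of 7, and the ether on C5 of 7 leaves only one hydroxyl beside the new acyl group, which fixes the 5,7,8 and excludes the 5,6,7 pattern. A second annulation at C6 should be slow because the first pyranone carbonyl deactivates ring A, and 7 is used in slight excess.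

Step 8
Reactants: 15 5,8-bis(benzyloxy)-7-hydroxy-3-methoxyflavone
Product: 16 5,8-bis(benzyloxy)-3-methoxy-7-(methoxymethoxy)flavone
Conditions: MOMCl, i-Pr2NEt, CH2Cl2, 0 °C → rt
Reagents that add atoms: chloromethyl methyl ether, COCCl
Why: O-alkylation (MOM acetal formation) of the single free, acidic 7-OH; an acetal is chosen because, unlike a silyl ether, it cannot shift to the neighbouring O8 once that oxygen is unmasked.

Step 9
Reactants: 16 5,8-bis(benzyloxy)-3-methoxy-7-(methoxymethoxy)flavone
Product: 17 5,8-dihydroxy-3-methoxy-7-(methoxymethoxy)flavone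
Conditions: H2 (1 atm), Pd/C (10%), EtOAc–THF, rt; filtered and used under Ar
Reagents that add atoms: none
Why: Heterogeneous hydrogenolysis of the two aryl benzyl ethers; the MOM acetal, the methyl ether and the tetrasubstituted C2=C3 bond of the pyranone should not react under neutral conditions.

Step 10
Reactants: 17 5,8-dihydroxy-3-methoxy-7-(methoxymethoxy)flavone; 18 (R)-2-methylbutanoic acid
Product: 20 5-hydroxy-3-methoxy-7-(methoxymethoxy)-4-oxo-2-phenyl-4H-chromen-8-yl (2R)-2-methylbutanoate, via O-acylisourea 19 (not isolated)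
Conditions: DCC (1.1 equiv), DMAP (0.1 equiv), CH2Cl2, 0 °C → rt, Ar
Reagents that add atoms: none
Why: Steglich esterification; the 5-OH is held in a hydrogen bond to the C4 carbonyl and is a poor nucleophile, so only the 8-OH should be acylated, and the stereocentre is carried unchanged from 18, low temperature and little DMAP guarding the α-carbon against epimerisation.

Step 11
Reactants: 20 5-hydroxy-3-methoxy-7-(methoxymethoxy)-4-oxo-2-phenyl-4H-chromen-8-yl (2R)-2-methylbutanoate
Product: 21 5,7-dihydroxy-3-methoxy-4-oxo-2-phenyl-4H-chromen-8-yl (2R)-2-methylbutanoate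
Conditions: ZnBr2 (1.5 equiv), n-PrSH (3 equiv), CH2Cl2, 0 °C → rt
Reagents that add atoms: none
Why: Lewis-acid-assisted thiolysis of the MOM acetal (the methoxymethyl group is passed to sulfur) under non-basic, non-hydrolytic conditions that should leave the aryl ester, its α-stereocentre and the 3-OMe untouched.

**Compound list**
1 | 3,4,5-trihydroxybenzaldehyde | O=Cc1cc(O)c(O)c(O)c1 | starting material
2 | 4-(benzyloxy)-3,5-dihydroxybenzaldehyde | O=Cc1cc(O)c(OCc2ccccc2)c(O)c1 | intermediate
3 | 4-(benzyloxy)-3,5-bis(methoxymethoxy)benzaldehyde | COCOc1cc(C=O)cc(OCOC)c1OCc1ccccc1 | intermediate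
4 | 4-(benzyloxy)-3,5-bis(methoxymethoxy)phenyl formate | COCOc1cc(OC=O)cc(OCOC)c1OCc1ccccc1 | intermediate
5 | 4-(benzyloxy)-3,5-bis(methoxymethoxy)phenol | COCOc1cc(O)cc(OCOC)c1OCc1ccccc1 | intermediate
6 | 2,5-bis(benzyloxy)-1,3-bis(methoxymethoxy)benzene | COCOc1cc(OCc2ccccc2)cc(OCOC)c1OCc1ccccc1 | intermediate
7 | 2,5-bis(benzyloxy)benzene-1,3-diol | Oc1cc(OCc2ccccc2)cc(O)c1OCc1ccccc1 | intermediate
8 | methyl methoxyacetate | COCC(=O)OC | starting material
9 | benzoyl chloride | O=C(Cl)c1ccccc1 | starting material
10 | lithium enolate of methyl methoxyacetate | [Li+].[O-]C(OC)=COC | intermediate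
11 | methyl 2-methoxy-3-oxo-3-phenylpropanoate (racemic, enolisable) | COC(=O)C(OC)C(=O)c1ccccc1 | intermediate
12 | benzoyl(methoxy)ketene | COC(=C=O)C(=O)c1ccccc1 | intermediate
13 | 2,5-bis(benzyloxy)-3-hydroxyphenyl 2-methoxy-3-oxo-3-phenylpropanoate | COC(C(=O)c1ccccc1)C(=O)Oc1cc(OCc2ccccc2)cc(O)c1OCc1ccccc1 | intermediate
14 | 1-[3,6-bis(benzyloxy)-2,4-dihydroxyphenyl]-2-methoxy-3-phenylpropane-1,3-dione | COC(C(=O)c1ccccc1)C(=O)c1c(O)c(OCc2ccccc2)c(O)cc1OCc1ccccc1 | intermediate
15 | 5,8-bis(benzyloxy)-7-hydroxy-3-methoxyflavone | COc1c(-c2ccccc2)oc2c(OCc3ccccc3)c(O)cc(OCc3ccccc3)c2c1=O | intermediate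
16 | 5,8-bis(benzyloxy)-3-methoxy-7-(methoxymethoxy)flavone | COCOc1cc(OCc2ccccc2)c2c(=O)c(OC)c(-c3ccccc3)oc2c1OCc1ccccc1 | intermediate
17 | 5,8-dihydroxy-3-methoxy-7-(methoxymethoxy)flavone | COCOc1cc(O)c2c(=O)c(OC)c(-c3ccccc3)oc2c1O | intermediate
18 | (R)-2-methylbutanoic acid | CC[C@@H](C)C(=O)O | starting material
19 | O-[(2R)-2-methylbutanoyl]-N,N'-dicyclohexylisourea | CC[C@@H](C)C(=O)OC(=NC1CCCCC1)NC1CCCCC1 | intermediate
20 | 5-hydroxy-3-methoxy-7-(methoxymethoxy)-4-oxo-2-phenyl-4H-chromen-8-yl (2R)-2-methylbutanoate | CC[C@@H](C)C(=O)Oc1c(OCOC)cc(O)c2c(=O)c(OC)c(-c3ccccc3)oc12 | intermediate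
21 | 5,7-dihydroxy-3-methoxy-4-oxo-2-phenyl-4H-chromen-8-yl (2R)-2-methylbutanoate | CC[C@@H](C)C(=O)Oc1c(O)cc(O)c2c(=O)c(OC)c(-c3ccccc3)oc12 | target

**Step count**
Total steps: 11. Longest linear sequence: 10 (steps 1–5 and 7–11); step 6 is the side branch.

**Steps most likely to fail**

Step 7. The benzyl group on the oxygen flanked by two phenols may be lost or may migrate at 240 °C. The sequence may also stall at the O-acyl stage, or close through the ester carbonyl. The fallback builds the same two bonds stepwise, sets out from 7 and comes back at 15. Hoesch acylation of 7 with methoxyacetonitrile (ZnCl2, HCl, Et2O, 0 °C) should give 1-[3,6-bis(benzyloxy)-2,4-dihydroxyphenyl]-2-methoxyethan-1-iminium chloride F1. Hydrolysis in hot water should give 1-[3,6-bis(benzyloxy)-2,4-dihydroxyphenyl]-2-methoxyethan-1-one F2. Allan–Robinson condensation with benzoic anhydride and PhCO2Na at 170–180 °C should give 5,8-bis(benzyloxy)-3-methoxy-4-oxo-2-phenyl-4H-chromen-7-yl benzoate F3. Brief treatment with KOH in aqueous ethanol removes the benzoate and gives 15.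

Step 11. The aryl ester may be cleaved or may shift to O7 while the acetal is removed under Lewis-acidic conditions. The fallback replaces the acetal by a benzyl ether so that the last step is a neutral hydrogenolysis; it sets out from 15 and comes back at 21. Hydrogenolysis of 15 (H2, Pd/C) should give 5,7,8-trihydroxy-3-methoxyflavone F4. One equivalent of BnBr with K2CO3 in acetone should alkylate the most acidic hydroxyl (O7, para to the carbonyl) to give 7-(benzyloxy)-5,8-dihydroxy-3-methoxyflavone F5. Steglich acylation with 18 (DCC, DMAP, through 19) should give 7-(benzyloxy)-5-hydroxy-3-methoxy-4-oxo-2-phenyl-4H-chromen-8-yl (2R)-2-methylbutanoate F6. Hydrogenolysis (H2, Pd/C, EtOAc) then gives 21.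

Step 1. Alkylation may occur on a flanking oxygen or a second time. The fallback uses deacylative alkylation of the peracetate; it sets out from 1 and comes back at 2. Ac2O in pyridine should give 3,4,5-triacetoxybenzaldehyde F7. BnBr, K2CO3 and KI in refluxing acetone should cleave only the most activated ester (para to the formyl group) and benzylate the phenoxide in the same flask, giving 3,5-diacetoxy-4-(benzyloxy)benzaldehyde F8. Mild methanolysis (K2CO3, MeOH, 0 °C) of the two remaining acetates gives 2.

**Further compounds**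
F1 | step 7 | 1-[3,6-bis(benzyloxy)-2,4-dihydroxyphenyl]-2-methoxyethan-1-iminium chloride | COCC(=[NH2+])c1c(O)c(OCc2ccccc2)c(O)cc1OCc1ccccc1.[Cl-]
F2 | step 7 | 1-[3,6-bis(benzyloxy)-2,4-dihydroxyphenyl]-2-methoxyethan-1-one | COCC(=O)c1c(O)c(OCc2ccccc2)c(O)cc1OCc1ccccc1
F3 | step 7 | 5,8-bis(benzyloxy)-3-methoxy-4-oxo-2-phenyl-4H-chromen-7-yl benzoate | COc1c(-c2ccccc2)oc2c(OCc3ccccc3)c(OC(=O)c3ccccc3)cc(OCc3ccccc3)c2c1=O
F4 | step 11 | 5,7,8-trihydroxy-3-methoxyflavone | COc1c(-c2ccccc2)oc2c(O)c(O)cc(O)c2c1=O
F5 | step 11 | 7-(benzyloxy)-5,8-dihydroxy-3-methoxyflavone | COc1c(-c2ccccc2)oc2c(O)c(OCc3ccccc3)cc(O)c2c1=O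
F6 | step 11 | 7-(benzyloxy)-5-hydroxy-3-methoxy-4-oxo-2-phenyl-4H-chromen-8-yl (2R)-2-methylbutanoate | CC[C@@H](C)C(=O)Oc1c(OCc2ccccc2)cc(O)c2c(=O)c(OC)c(-c3ccccc3)oc12
F7 | step 1 | 3,4,5-triacetoxybenzaldehyde | CC(=O)Oc1cc(C=O)cc(OC(C)=O)c1OC(C)=O
F8 | step 1 | 3,5-diacetoxy-4-(benzyloxy)benzaldehyde | CC(=O)Oc1cc(C=O)cc(OC(C)=O)c1OCc1ccccc1
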